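All runs are calculated for substances that don't exist.

The constants of this flask are not given, so the two earlier runs have to stand in for them as rates.

| flask | substrate | gas phase | remark | time |
|---|---|---|---|---|
| ochre | 0.50 M | 200 mM (held) | run made earlier |  |
| green | 2 M | 200 mM (held) | run made earlier |  |
| flask | 1.0 M | 200 mM (held) |  | 2.0 min |

- ochre (time / min: target / %): 0.200: 3.7; 0.417: 9.9; 1.00: 19.9; 2.50: 20.6
- green (time / min: target / %): 0.200: 2.4; 0.417: 3.2; 1.00: 6.8; 2.50: 8.2

(each reading ± 0.5 percentage points)

* target at 2.0 min, in percent of the substrate charged
* concentration of dissolved gas in solution at 2.0 min, in percent of saturation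

- at the start none of the gas phase is in solution

Read over the first interval, the start rate r (initial rate) of target is 92.5 mM min⁻¹ in the ochre run and 240 mM min⁻¹ in the green run. A charge larger by a factor 4.00 thus raises r by a factor 2.59, which is the charge to the power 0.688. Between the last two readings the mean net rates are 2.33 mM min⁻¹ and 18.7 mM min⁻¹, down by factors of about 39.7 and 12.8. Such a mean cannot tell a steady level from a rise and fall between the two readings, so taking the last reading as the level of target at 2.0 min is an assumption of my reckoning.

Last target over r gives 1.11 min for ochre; this is the working time w, the time at the start rate that makes as much target as the last reading shows. Green gives 0.683 min, so w shrinks as the charge to the power 0.352. All these values carry the scatter of the readings. For the flask at 1.0 M, my reckoning gives r = 149 mM min⁻¹ and w = 0.872 min, hence target 13.0%.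

The forecast puts target at 13% (11.5% to 14.5%) and dissolved gas at 72% of saturation (55% to 88%), on the ground that “the target is capped by gas absorbed during the substrate's lifetime”.

The flask gives 14.4% of target and 68.4% of saturation, both inside those ranges. At 0.200 min the step to homo dimer had 45% of its turnover behind it while dissolved gas stood at 20.1% of saturation, and at 0.746 min target was still made 3.29 times faster than it was used up. By 2.00 min substrate was down to 10.1%, with homo dimer at 63.2%, counted by the substrate it holds, and over-reacted product at 6.27%.

    2 substrate → homo dimer (k = 0.0170 M⁻¹ s⁻¹)
    substrate + target → side product (k = 0.00990 M⁻¹ s⁻¹)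
    dissolved gas + target → over-reacted product (k = 0.0460 M⁻¹ s⁻¹)
    substrate + dissolved gas ⇌ target (K = 17.0 M⁻¹, k = 0.130 M⁻¹ s⁻¹)
    gas phase ⇌ dissolved gas, rate k5*(csat - [dissolved gas]) (kL = 0.0330 s⁻¹)

For the neighbouring flask with 0.40 M of substrate, below both runs, w becomes 1.20 min and r becomes 79.3 mM min⁻¹, so target comes to 23.8%. That flask gives 25.4%.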